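Readings and results come from a simulation for an exercise.

The number I started from was the 0.500 equiv of reagent in the flask, since it sets what the charge allows whatever the clock says.

common to all: free catalyst 0.27 mol%

| charge | substrate | reagent | remark | time |
|---|---|---|---|---|
| ash | 0.30 M | 0.50 equiv | run made earlier |  |
| flask | 0.20 M | 0.500 equiv |  | 25 min |

- ash (time / min: substrate / %, target / %): 0.167: 75.5, 24.3; 0.417: 60.5, 39.2; 0.667: 54.0, 45.3; 1.00: 52.8, 48.2; 1.50: 50.9, 50.1; 2.00: 50.1, 49.5; 2.50: 51.2, 50.3

(each reading ± 0.5 percentage points)

- what may be going on: substrate + reagent + free catalyst -> target + free catalyst; 2 free catalyst -> spent catalyst
- the reaction counts as stopped when no species that holds the substrate changes by six tenths of a point or more over the second half of the time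
- no earlier run changes the charge of free catalyst; that part of a forecast is a guess

* why nothing more happens at 25 min, or that something still does (it is still moving / no working catalyst is left / all of the substrate has reacted / the reagent has run out first)
* share of the substrate used up at 25 min
* target at 25 min, in percent of the substrate charged

I built the flask up one process at a time. With the main step by itself, substrate + reagent + free catalyst → target + free catalyst, I divided the rate at which substrate goes by the rate at which reagent goes. Each turn takes one of each, so the ratio is 1, time and catalyst drop out, and substrate used equals reagent used. That gave Y = 50.0 %, the equivalents of reagent read as a percentage of the substrate charged, my reagent ceiling, with reagent as the limiting reagent.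

Adding two free catalyst → spent catalyst left that ratio as it was, since this step touches neither substrate nor reagent, but it could stop the flask below Y. The ash run spoke against a stop: its target read 50.1 % at 1.50 min, against a ceiling of 50.0 % for that run.

Last came the dilution from 0.30 M in the ash run to 0.20 M in the flask, which I expected to slow the main step by a factor I could not read from one run. The flask's 25 min is 16.7 times the ash run's 1.50 min, though the catalyst's survival over that stretch was a guess. My number stayed at Y.

The forecast gave 50 % conversion and 50 % target, with the verdict "the reagent has run out first", holding that “the reagent, not the catalyst, ended that run”.

The flask gave 50.0 % conversion and 50.0 % target at 25 min, and the verdict was the same: the reagent has run out first.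

    substrate + reagent + free catalyst → target + free catalyst, rate k1*[substrate]*[reagent]*[free catalyst]/(1 + ([substrate]/sat1)) (16.9 mM, k = 5510 M⁻² s⁻¹)
    2 free catalyst → spent catalyst (k = 4.87 M⁻¹ s⁻¹)

The flask's target stood on Y = 50.0 %, with 0 % of the reagent left against 50 % of the substrate. At 2.50 min reagent was already down to 0.778 % of its charge while free catalyst still stood at 55.9 %. The neighbouring flask, the same but for 0.200 equiv of reagent, has a ceiling of 20.0 % by the same reckoning, and it gave 20.0 % target at 25 min, with 80 % of its substrate left.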